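The two aryl bonds of the ring M dihydrofuran, C2'–ring E and C3'–ring F, are the disconnection: these vicinal methine carbons are read as the two ends of an (E)-alkene on ring M. In step 7 a palladium-catalysed conjunctive coupling unites a ring M styrenylboronate, 2,4-dimethoxyphenyllithium and 3,5-dimethoxyphenyl triflate. It makes both C–aryl bonds and both stereocentres and leaves boron on C2' as the future O1'. The precursor is the (E)-alkenylboronate of a hindered acenaphthene diol, with OMOM beside a C7' bromine installed beforehand. The bromine later delivers ring M as the migrating aryl of a second such coupling that builds C2 and C3.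

Key step: step 7

Locants: unprimed numbers belong to the dihydrobenzofuran built on ring A, primed numbers to the one built on ring M. Ring B is the 4-oxygenated styryl ring, ring E the 2,4-dioxygenated ring on C2', ring F the 3,5-dioxygenated ring on C3', ring G the 3,5-dioxygenated ring on C3. "mac" is the diolate of diol 7.

Assumption: the (Sp,Sp) enantiomer of the MandyPhos ligand is taken to give the 3'S (and 3S) sense; if the sense proves opposite, the (Rp,Rp) ligand is used in steps 7 and 15 and nothing else changes.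

Design remarks:
- The C7' bromine is carried from the first step, because bromination after the coupling could not tell ring M from the equally activated rings E and F.
- The boron ligand is mac, not pinacol, because β-substituted alkenyl ate complexes of pinacol esters mainly undergo direct Suzuki–Miyaura transfer.
- Each MOM group is removed before the C–B bond is oxidised, so the easily ionised benzylic alcohol never meets acid.
- Ring A carries two MOM groups: its two oxygens are equivalent, so no desymmetrisation is needed and the C4 hydroxyl is left free after the second ring closure.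

Step 1
Reactants: 1 2-bromo-5-methoxyphenol
Product: 2 1-bromo-4-methoxy-2-(methoxymethoxy)benzene
Conditions: MOMCl, i-Pr2NEt, CH2Cl2, 0 °C→rt
Reagents that add atoms: chloromethyl methyl ether, COCCl
Why: O-alkylation of the phenoxide with the chloromethyl ether (MOM protection) masks the future O1' with a group that also directs the metalation of step 2.

Step 2
Reactants: 2 1-bromo-4-methoxy-2-(methoxymethoxy)benzene
Product: 4 3-bromo-6-methoxy-2-(methoxymethoxy)benzaldehyde, via aryllithium 3 (not isolated)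
Conditions: LiTMP (lithium 2,2,6,6-tetramethylpiperidide), THF, −78 °C; DMF, −78→0 °C; H2O
Reagents that add atoms: N,N-dimethylformamide, CN(C)C=O
Why: Directed ortho-metalation by an amide base, which does not undergo lithium–bromine exchange, takes the proton flanked by OMOM and OMe, and formylation with DMF places the aldehyde between the two oxygens with bromine beside the OMOM group.

Step 3
Reactants: 4 3-bromo-6-methoxy-2-(methoxymethoxy)benzaldehyde
Product: 5 1-bromo-3-ethynyl-4-methoxy-2-(methoxymethoxy)benzene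
Conditions: dimethyl (1-diazo-2-oxopropyl)phosphonate, K2CO3, MeOH/THF, 0 °C→rt
Reagents that add atoms: dimethyl (1-diazo-2-oxopropyl)phosphonate, COP(=O)(OC)C(=[N+]=[N-])C(C)=O
Why: Seyferth–Gilbert homologation in its Ohira–Bestmann form converts the aryl aldehyde into the terminal alkyne under mild carbonate conditions that leave the MOM ether and the aryl bromide alone.

Step 4
Reactants: 6 acenaphthylene-1,2-dione
Product: 7 cis-1,2-dimethyl-1,2-dihydroacenaphthylene-1,2-diol
Conditions: AlMe3 (3 equiv), toluene, 0 °C→rt; aqueous work-up; recrystallisation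
Reagents that add atoms: trimethylaluminium, C[Al](C)C
Why: Double 1,2-addition of methyl to the 1,2-dione, in which the second methyl enters anti to the bulky aluminium alkoxide, should give the cis (meso) diol, and crystallisation removes any trans isomer.

Step 5
Reactants: 5 1-bromo-3-ethynyl-4-methoxy-2-(methoxymethoxy)benzene; 7 cis-1,2-dimethyl-1,2-dihydroacenaphthylene-1,2-diol
Product: 9 B(mac) ester of (E)-2-[3-bromo-6-methoxy-2-(methoxymethoxy)phenyl]ethenylboronic acid, via alkenyl catechol boronate 8 (not isolated)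
Conditions: catecholborane, Cy2BH (5 mol %), THF, rt; then 7, rt
Reagents that add atoms: catecholborane, B1Oc2ccccc2O1
Why: Dialkylborane-catalysed hydroboration of the terminal alkyne is syn and anti-Markovnikov and so fixes the E geometry, and the labile catechol ester is then exchanged for the tertiary cis-diol (transesterification).

Step 6
Reactants: 10 3,5-dimethoxyphenol
Product: 11 3,5-dimethoxyphenyl trifluoromethanesulfonate
Conditions: Tf2O, pyridine, CH2Cl2, 0 °C
Reagents that add atoms: trifluoromethanesulfonic anhydride, O=S(=O)(OS(=O)(=O)C(F)(F)F)C(F)(F)F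
Why: O-sulfonylation of the phenol gives the aryl triflate that serves as electrophile in steps 7 and 15.

Step 7
Reactants: 9 B(mac) ester of (E)-2-[3-bromo-6-methoxy-2-(methoxymethoxy)phenyl]ethenylboronic acid; 12 1-bromo-2,4-dimethoxybenzene; 11 3,5-dimethoxyphenyl trifluoromethanesulfonate
Product: 15 B(mac) ester of (1R,2S)-2-[3-bromo-6-methoxy-2-(methoxymethoxy)phenyl]-1-(2,4-dimethoxyphenyl)-2-(3,5-dimethoxyphenyl)ethylboronic acid, via 2,4-dimethoxyphenyllithium 13 (not isolated), via lithium ate complex 14 (not isolated)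
Conditions: 12, t-BuLi (2 equiv), Et2O, −78 °C; then 9, −78 °C→rt; solvent switch to THF; Pd(OAc)2 (3 mol %), (Sp,Sp)-MandyPhos (3.6 mol %), KOTf, 11, 60 °C
Reagents that add atoms: none
Why: Aryllithium 13 adds to the boron of 9 to give the four-coordinate ate complex 14; the aryl–palladium cation formed by oxidative addition of zerovalent palladium to triflate 11 binds the alkene and induces a 1,2-shift of the 2,4-dimethoxyphenyl group from boron to C2' anti to palladium, and reductive elimination then joins C3' to ring F. This is the enantioselective conjunctive cross-coupling of β-substituted alkenylboron ate complexes with aryl triflates, in which the hindered mac ester holds back direct Suzuki–Miyaura transfer. No ring is closed. C3' is set by the alkene face that the palladium–MandyPhos complex selects, and C2' follows from the stereospecific anti addition across the E alkene, which gives the (1R,2S) boronate. The step needs oxidative addition at the triflate and not at the C7' bromide: the chelating bisphosphine favours C–OTf insertion, the bromide is electron-rich and flanked by OMOM, and KOTf removes the bromide ion left by the lithium–bromine exchange.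

Step 8
Reactants: 15 B(mac) ester of (1R,2S)-2-[3-bromo-6-methoxy-2-(methoxymethoxy)phenyl]-1-(2,4-dimethoxyphenyl)-2-(3,5-dimethoxyphenyl)ethylboronic acid
Product: 17 6-bromo-2-[(1S,2R)-2-(2,4-dimethoxyphenyl)-1-(3,5-dimethoxyphenyl)-2-hydroxyethyl]-3-methoxyphenol, via phenol boronate 16 (not isolated)
Conditions: HCl (cat.), MeOH/THF, 45 °C; then NaOH, H2O2, THF/H2O, 0 °C→rt
Reagents that add atoms: hydrogen peroxide, OO
Why: Acid-catalysed acetal methanolysis frees the phenol while C2' still carries boron, and the peroxide oxidation of the C–B bond (1,2-shift from boron to oxygen) then gives the alcohol with retention at C2'.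

Step 9
Reactants: 17 6-bromo-2-[(1S,2R)-2-(2,4-dimethoxyphenyl)-1-(3,5-dimethoxyphenyl)-2-hydroxyethyl]-3-methoxyphenol
Product: 18 (2S,3S)-7-bromo-2-(2,4-dimethoxyphenyl)-3-(3,5-dimethoxyphenyl)-4-methoxy-2,3-dihydro-1-benzofuran
Conditions: PPh3, DIAD, THF, 0 °C→rt
Reagents that add atoms: none
Why: Mitsunobu cycloetherification (5-exo-tet) lets the phenol displace the activated benzylic oxygen with inversion at C2', turning the anti adduct into the trans (2S,3S) ring; an ion-pair pathway would end at the same, more stable trans isomer.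

Step 10
Reactants: 19 3,5-dihydroxybenzaldehyde
Product: 20 3,5-bis(methoxymethoxy)benzaldehyde
Conditions: MOMCl, i-Pr2NEt, CH2Cl2, 0 °C→rt
Reagents that add atoms: chloromethyl methyl ether, COCCl
Why: Double O-alkylation (MOM protection) gives a symmetric bis-acetal whose two oxygens direct the later metalation and are released together in step 16.

Step 11
Reactants: 20 3,5-bis(methoxymethoxy)benzaldehyde; 21 diethyl (4-methoxybenzyl)phosphonate
Product: 22 1-[(E)-2-(4-methoxyphenyl)ethenyl]-3,5-bis(methoxymethoxy)benzene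
Conditions: NaH, THF, 0 °C→rt
Reagents that add atoms: none
Why: Horner–Wadsworth–Emmons olefination of an aryl aldehyde with a benzylic phosphonate anion gives the (E)-stilbene under thermodynamic control of the elimination.

Step 12
Reactants: 22 1-[(E)-2-(4-methoxyphenyl)ethenyl]-3,5-bis(methoxymethoxy)benzene
Product: 24 4-[(E)-2-(4-methoxyphenyl)ethenyl]-2,6-bis(methoxymethoxy)benzaldehyde, via aryllithium 23 (not isolated)
Conditions: n-BuLi, THF, −20→0 °C; DMF, −78 °C→rt; H2O
Reagents that add atoms: N,N-dimethylformamide, CN(C)C=O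
Why: Directed ortho-metalation at the position flanked by two chelating MOM ethers is fast enough at low temperature to outrun addition to the stilbene, and DMF formylates the aryllithium.

Step 13
Reactants: 24 4-[(E)-2-(4-methoxyphenyl)ethenyl]-2,6-bis(methoxymethoxy)benzaldehyde
Product: 25 2-ethynyl-5-[(E)-2-(4-methoxyphenyl)ethenyl]-1,3-bis(methoxymethoxy)benzene
Conditions: dimethyl (1-diazo-2-oxopropyl)phosphonate, K2CO3, MeOH/THF, 0 °C→rt
Reagents that add atoms: dimethyl (1-diazo-2-oxopropyl)phosphonate, COP(=O)(OC)C(=[N+]=[N-])C(C)=O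
Why: Seyferth–Gilbert homologation (Ohira–Bestmann form) again turns the aldehyde into the terminal alkyne without touching the acetals or the stilbene.

Step 14
Reactants: 25 2-ethynyl-5-[(E)-2-(4-methoxyphenyl)ethenyl]-1,3-bis(methoxymethoxy)benzene; 7 cis-1,2-dimethyl-1,2-dihydroacenaphthylene-1,2-diol
Product: 27 B(mac) ester of (E)-2-{4-[(E)-2-(4-methoxyphenyl)ethenyl]-2,6-bis(methoxymethoxy)phenyl}ethenylboronic acid, via alkenyl catechol boronate 26 (not isolated)
Conditions: catecholborane, Cy2BH (5 mol %), THF, rt; then 7, rt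
Reagents that add atoms: catecholborane, B1Oc2ccccc2O1
Why: Catalysed syn hydroboration is selective for the terminal alkyne over the internal stilbene alkene and gives the (E)-alkenylboron compound, which is transesterified to the mac ester.

Step 15
Reactants: 18 (2S,3S)-7-bromo-2-(2,4-dimethoxyphenyl)-3-(3,5-dimethoxyphenyl)-4-methoxy-2,3-dihydro-1-benzofuran; 27 B(mac) ester of (E)-2-{4-[(E)-2-(4-methoxyphenyl)ethenyl]-2,6-bis(methoxymethoxy)phenyl}ethenylboronic acid; 11 3,5-dimethoxyphenyl trifluoromethanesulfonate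
Product: 30 B(mac) ester of (1R,2S)-1-[(2S,3S)-2-(2,4-dimethoxyphenyl)-3-(3,5-dimethoxyphenyl)-4-methoxy-2,3-dihydro-1-benzofuran-7-yl]-2-(3,5-dimethoxyphenyl)-2-{4-[(E)-2-(4-methoxyphenyl)ethenyl]-2,6-bis(methoxymethoxy)phenyl}ethylboronic acid, via ring M aryllithium 28 (not isolated), via lithium ate complex 29 (not isolated)
Conditions: 18, t-BuLi (2 equiv), THF, −78 °C; then 27, −78 °C→rt; Pd(OAc)2 (5 mol %), (Sp,Sp)-MandyPhos (6 mol %), KOTf, 11, THF, 60 °C
Reagents that add atoms: none
Why: The conjunctive cross-coupling of step 7 is repeated with the lithium–bromine exchange product 28 as the 2,4-dioxygenated migrating aryl, so that the palladium–MandyPhos catalyst sets C3 by face selection (catalyst control, the ring M centres being remote) and anti addition across the E alkene fixes C2 relative to it.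

Step 16
Reactants: 30 B(mac) ester of (1R,2S)-1-[(2S,3S)-2-(2,4-dimethoxyphenyl)-3-(3,5-dimethoxyphenyl)-4-methoxy-2,3-dihydro-1-benzofuran-7-yl]-2-(3,5-dimethoxyphenyl)-2-{4-[(E)-2-(4-methoxyphenyl)ethenyl]-2,6-bis(methoxymethoxy)phenyl}ethylboronic acid
Product: 32 2-[(1S,2R)-2-[(2S,3S)-2-(2,4-dimethoxyphenyl)-3-(3,5-dimethoxyphenyl)-4-methoxy-2,3-dihydro-1-benzofuran-7-yl]-1-(3,5-dimethoxyphenyl)-2-hydroxyethyl]-5-[(E)-2-(4-methoxyphenyl)ethenyl]benzene-1,3-diol, via bisphenol boronate 31 (not isolated)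
Conditions: NaHSO4·SiO2, CH2Cl2, rt; filter; then NaOH, H2O2, THF/H2O, 0 °C→rt
Reagents that add atoms: hydrogen peroxide, OO
Why: A mild solid acid selective for phenolic MOM ethers hydrolyses both acetals without ionising the C2'–O1' bond of the ring M dihydrofuran, and peroxide oxidation of the C–B bond then gives the alcohol with retention at C2.

Step 17
Reactants: 32 2-[(1S,2R)-2-[(2S,3S)-2-(2,4-dimethoxyphenyl)-3-(3,5-dimethoxyphenyl)-4-methoxy-2,3-dihydro-1-benzofuran-7-yl]-1-(3,5-dimethoxyphenyl)-2-hydroxyethyl]-5-[(E)-2-(4-methoxyphenyl)ethenyl]benzene-1,3-diol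
Product: 33 (2S,3S)-2-[(2S,3S)-2-(2,4-dimethoxyphenyl)-3-(3,5-dimethoxyphenyl)-4-methoxy-2,3-dihydro-1-benzofuran-7-yl]-3-(3,5-dimethoxyphenyl)-6-[(E)-2-(4-methoxyphenyl)ethenyl]-2,3-dihydro-1-benzofuran-4-ol
Conditions: PPh3, DIAD, THF, 0 °C→rt
Reagents that add atoms: none
Why: Mitsunobu cycloetherification (5-exo-tet) by either of the two equivalent ring A phenols inverts C2 to give the trans (2S,3S) ring and leaves the other phenol as the free C4 hydroxyl.

Step 18
Reactants: 33 (2S,3S)-2-[(2S,3S)-2-(2,4-dimethoxyphenyl)-3-(3,5-dimethoxyphenyl)-4-methoxy-2,3-dihydro-1-benzofuran-7-yl]-3-(3,5-dimethoxyphenyl)-6-[(E)-2-(4-methoxyphenyl)ethenyl]-2,3-dihydro-1-benzofuran-4-ol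
Product: 34 gnetumontanin B
Conditions: BBr3 (excess), CH2Cl2, −78 °C→rt; then MeOH, H2O
Reagents that add atoms: none
Why: Lewis-acid cleavage of the eight aryl methyl ethers (boron tribromide demethylation) should release all phenols, the trans dihydrofurans being the thermodynamic form to which any reversibly opened C–O bond recloses, with C3 and C3' untouched.

Compound list

1 | 2-bromo-5-methoxyphenol | COc1ccc(Br)c(O)c1 | starting material
2 | 1-bromo-4-methoxy-2-(methoxymethoxy)benzene | COCOc1cc(OC)ccc1Br | intermediate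
3 | [3-bromo-6-methoxy-2-(methoxymethoxy)phenyl]lithium (not isolated) | COCOc1c([Li])c(OC)ccc1Br | intermediate
4 | 3-bromo-6-methoxy-2-(methoxymethoxy)benzaldehyde | COCOc1c(C=O)c(OC)ccc1Br | intermediate
5 | 1-bromo-3-ethynyl-4-methoxy-2-(methoxymethoxy)benzene | COCOc1c(C#C)c(OC)ccc1Br | intermediate
6 | acenaphthylene-1,2-dione | O=C1C(=O)c2cccc3cccc1c23 | starting material
7 | cis-(1R,2S)-1,2-dimethyl-1,2-dihydroacenaphthylene-1,2-diol (meso) | C[C@@]1(O)c2cccc3cccc(c23)[C@]1(C)O | intermediate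
8 | 2-{(E)-2-[3-bromo-6-methoxy-2-(methoxymethoxy)phenyl]ethenyl}-1,3,2-benzodioxaborole (not isolated) | COCOc1c(/C=C/B2Oc3ccccc3O2)c(OC)ccc1Br | intermediate
9 | B(mac) ester of (E)-2-[3-bromo-6-methoxy-2-(methoxymethoxy)phenyl]ethenylboronic acid | COCOc1c(/C=C/B2O[C@]3(C)c4cccc5cccc(c45)[C@]3(C)O2)c(OC)ccc1Br | intermediate
10 | 3,5-dimethoxyphenol | COc1cc(O)cc(OC)c1 | starting material
11 | 3,5-dimethoxyphenyl trifluoromethanesulfonate | COc1cc(OS(=O)(=O)C(F)(F)F)cc(OC)c1 | intermediate
12 | 1-bromo-2,4-dimethoxybenzene | COc1ccc(Br)c(OC)c1 | starting material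
13 | (2,4-dimethoxyphenyl)lithium (not isolated) | [Li]c1ccc(OC)cc1OC | intermediate
14 | lithium ate complex of 9 with the 2,4-dimethoxyphenyl group on boron (both epimers at boron; not isolated) | [Li+].COCOc1c(/C=C/[B-]2(c3ccc(OC)cc3OC)O[C@]4(C)c5cccc6cccc(c56)[C@]4(C)O2)c(OC)ccc1Br | intermediate
15 | B(mac) ester of (1R,2S)-2-[3-bromo-6-methoxy-2-(methoxymethoxy)phenyl]-1-(2,4-dimethoxyphenyl)-2-(3,5-dimethoxyphenyl)ethylboronic acid | COCOc1c(Br)ccc(OC)c1[C@H](c1cc(OC)cc(OC)c1)[C@@H](B1O[C@]2(C)c3cccc4cccc(c34)[C@]2(C)O1)c1ccc(OC)cc1OC | intermediate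
16 | B(mac) ester of (1R,2S)-2-(3-bromo-2-hydroxy-6-methoxyphenyl)-1-(2,4-dimethoxyphenyl)-2-(3,5-dimethoxyphenyl)ethylboronic acid (not isolated) | Oc1c(Br)ccc(OC)c1[C@H](c1cc(OC)cc(OC)c1)[C@@H](B1O[C@]2(C)c3cccc4cccc(c34)[C@]2(C)O1)c1ccc(OC)cc1OC | intermediate
17 | 6-bromo-2-[(1S,2R)-2-(2,4-dimethoxyphenyl)-1-(3,5-dimethoxyphenyl)-2-hydroxyethyl]-3-methoxyphenol | Oc1c(Br)ccc(OC)c1[C@H](c1cc(OC)cc(OC)c1)[C@@H](O)c1ccc(OC)cc1OC | intermediate
18 | (2S,3S)-7-bromo-2-(2,4-dimethoxyphenyl)-3-(3,5-dimethoxyphenyl)-4-methoxy-2,3-dihydro-1-benzofuran | Brc1ccc(OC)c2c1O[C@H](c1ccc(OC)cc1OC)[C@H]2c1cc(OC)cc(OC)c1 | intermediate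
19 | 3,5-dihydroxybenzaldehyde | O=Cc1cc(O)cc(O)c1 | starting material
20 | 3,5-bis(methoxymethoxy)benzaldehyde | COCOc1cc(C=O)cc(OCOC)c1 | intermediate
21 | diethyl (4-methoxybenzyl)phosphonate | CCOP(=O)(Cc1ccc(OC)cc1)OCC | starting material
22 | 1-[(E)-2-(4-methoxyphenyl)ethenyl]-3,5-bis(methoxymethoxy)benzene | COCOc1cc(/C=C/c2ccc(OC)cc2)cc(OCOC)c1 | intermediate
23 | {4-[(E)-2-(4-methoxyphenyl)ethenyl]-2,6-bis(methoxymethoxy)phenyl}lithium (not isolated) | COCOc1cc(/C=C/c2ccc(OC)cc2)cc(OCOC)c1[Li] | intermediate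
24 | 4-[(E)-2-(4-methoxyphenyl)ethenyl]-2,6-bis(methoxymethoxy)benzaldehyde | COCOc1cc(/C=C/c2ccc(OC)cc2)cc(OCOC)c1C=O | intermediate
25 | 2-ethynyl-5-[(E)-2-(4-methoxyphenyl)ethenyl]-1,3-bis(methoxymethoxy)benzene | COCOc1cc(/C=C/c2ccc(OC)cc2)cc(OCOC)c1C#C | intermediate
26 | 2-[(E)-2-{4-[(E)-2-(4-methoxyphenyl)ethenyl]-2,6-bis(methoxymethoxy)phenyl}ethenyl]-1,3,2-benzodioxaborole (not isolated) | COCOc1cc(/C=C/c2ccc(OC)cc2)cc(OCOC)c1/C=C/B1Oc2ccccc2O1 | intermediate
27 | B(mac) ester of (E)-2-{4-[(E)-2-(4-methoxyphenyl)ethenyl]-2,6-bis(methoxymethoxy)phenyl}ethenylboronic acid | COCOc1cc(/C=C/c2ccc(OC)cc2)cc(OCOC)c1/C=C/B1O[C@]2(C)c3cccc4cccc(c34)[C@]2(C)O1 | intermediate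
28 | [(2S,3S)-2-(2,4-dimethoxyphenyl)-3-(3,5-dimethoxyphenyl)-4-methoxy-2,3-dihydro-1-benzofuran-7-yl]lithium (not isolated) | [Li]c1ccc(OC)c2c1O[C@H](c1ccc(OC)cc1OC)[C@H]2c1cc(OC)cc(OC)c1 | intermediate
29 | lithium ate complex of 27 with the ring M aryl group of 28 on boron (both epimers at boron; not isolated) | [Li+].COCOc1cc(/C=C/c2ccc(OC)cc2)cc(OCOC)c1/C=C/[B-]1(c2ccc(OC)c3c2O[C@H](c2ccc(OC)cc2OC)[C@H]3c2cc(OC)cc(OC)c2)O[C@]2(C)c3cccc4cccc(c34)[C@]2(C)O1 | intermediate
30 | B(mac) ester of (1R,2S)-1-[(2S,3S)-2-(2,4-dimethoxyphenyl)-3-(3,5-dimethoxyphenyl)-4-methoxy-2,3-dihydro-1-benzofuran-7-yl]-2-(3,5-dimethoxyphenyl)-2-{4-[(E)-2-(4-methoxyphenyl)ethenyl]-2,6-bis(methoxymethoxy)phenyl}ethylboronic acid | COCOc1cc(/C=C/c2ccc(OC)cc2)cc(OCOC)c1[C@H](c1cc(OC)cc(OC)c1)[C@@H](B1O[C@]2(C)c3cccc4cccc(c34)[C@]2(C)O1)c1ccc(OC)c2c1O[C@H](c1ccc(OC)cc1OC)[C@H]2c1cc(OC)cc(OC)c1 | intermediate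
31 | B(mac) ester of the corresponding 2,6-dihydroxyphenyl compound (both MOM groups of 30 removed; not isolated) | Oc1cc(/C=C/c2ccc(OC)cc2)cc(O)c1[C@H](c1cc(OC)cc(OC)c1)[C@@H](B1O[C@]2(C)c3cccc4cccc(c34)[C@]2(C)O1)c1ccc(OC)c2c1O[C@H](c1ccc(OC)cc1OC)[C@H]2c1cc(OC)cc(OC)c1 | intermediate
32 | 2-[(1S,2R)-2-[(2S,3S)-2-(2,4-dimethoxyphenyl)-3-(3,5-dimethoxyphenyl)-4-methoxy-2,3-dihydro-1-benzofuran-7-yl]-1-(3,5-dimethoxyphenyl)-2-hydroxyethyl]-5-[(E)-2-(4-methoxyphenyl)ethenyl]benzene-1,3-diol | Oc1cc(/C=C/c2ccc(OC)cc2)cc(O)c1[C@H](c1cc(OC)cc(OC)c1)[C@@H](O)c1ccc(OC)c2c1O[C@H](c1ccc(OC)cc1OC)[C@H]2c1cc(OC)cc(OC)c1 | intermediate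
33 | (2S,3S)-2-[(2S,3S)-2-(2,4-dimethoxyphenyl)-3-(3,5-dimethoxyphenyl)-4-methoxy-2,3-dihydro-1-benzofuran-7-yl]-3-(3,5-dimethoxyphenyl)-6-[(E)-2-(4-methoxyphenyl)ethenyl]-2,3-dihydro-1-benzofuran-4-ol (octamethyl ether of the target) | COc1ccc(/C=C/c2cc(O)c3c(c2)O[C@H](c2ccc(OC)c4c2O[C@H](c2ccc(OC)cc2OC)[C@H]4c2cc(OC)cc(OC)c2)[C@H]3c2cc(OC)cc(OC)c2)cc1 | intermediate
34 | gnetumontanin B, (2S,3S,2'S,3'S) | Oc1ccc(/C=C/c2cc(O)c3c(c2)O[C@H](c2ccc(O)c4c2O[C@H](c2ccc(O)cc2O)[C@H]4c2cc(O)cc(O)c2)[C@H]3c2cc(O)cc(O)c2)cc1 | target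

Total step count: 18. Longest linear sequence: 11 steps (1, 2, 3, 5, 7, 8, 9, 15, 16, 17, 18).

Steps most likely to fail

Step 7. At the congested alkene, direct transfer of an organic group from boron to palladium (Suzuki–Miyaura pathway) or β-hydride loss from the alkylpalladium may outrun the metallate shift. Palladium may also insert into the C7' bromide, or the face selectivity may be too low. The fallback drops the catalytic three-component union for a polar, stepwise build of the same ring, and sets out from aldehyde 4. Addition of commercial 3,5-dimethoxyphenylmagnesium chloride gives [3-bromo-6-methoxy-2-(methoxymethoxy)phenyl](3,5-dimethoxyphenyl)methanol F1. Dess–Martin oxidation gives the diaryl ketone F2, and Corey–Chaykovsky methylenation (trimethylsulfonium iodide, KOt-Bu, DMSO) gives the 2,2-diaryloxirane F3. ZnI2 then induces Meinwald rearrangement to the 2,2-diarylacetaldehyde F4. The Grignard reagent made from 12 and magnesium adds to it to give the 1,2,2-triarylethanol F5 as a racemic mixture of diastereomers. Catalytic HCl in MeOH removes the MOM group and closes the C2'–O1' bond through the ring E-stabilised benzylic cation, trans under thermodynamic control. This gives the racemate of 18 and its (2R,3R) enantiomer F6, and preparative chromatography on a chiral stationary phase delivers 18, where the route is rejoined.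

Step 15. Lithium–bromine exchange on the advanced bromide may be accompanied by deprotonation or ring opening. Ate formation and the metallate shift may be slow with the bulky ring M aryl, and catalyst and substrate may be mismatched so that face selection at C3 is poor. The cationic arylpalladium may also arylate the stilbene. The fallback replaces the coupling by aryllithium addition to an aldehyde and cationic ring closure; it sets out from aldehyde 24 and bromide 18. Aldehyde 24 and 3,5-dimethoxyphenylmagnesium chloride give the diarylmethanol F7. Dess–Martin oxidation gives the ketone F8, Corey–Chaykovsky methylenation gives the oxirane F9, and ZnI2 gives the 2,2-diarylacetaldehyde F10. Aryllithium 28, made from 18 as in step 15, adds to F10 to give the alcohol F11 as a mixture at both new centres. Mild acid (NaHSO4·SiO2, then catalytic HCl in MeOH if needed) removes both MOM groups and closes the C2–O1 bond through the ring M-stabilised cation, trans under thermodynamic control. The products are 33 and its (2R,3R,2'S,3'S) diastereomer F12, which are diastereomers and are separated on silica; the route is rejoined at 33.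

Step 18. The Lewis acid may ionise the benzylic C2–O1 and C2'–O1' bonds and lead to ring-opened or rearranged material, and cleavage of eight ethers may stop short. The fallback sets out from 33 and ends at 34: nucleophilic demethylation with excess NaSEt in DMF at 130 °C, followed by acidification. The thiolate attacks the methyl carbons by an SN2 path with no Lewis acid present, and the phenoxides formed are inert to further attack.

Further compounds

F1 | step 7 | [3-bromo-6-methoxy-2-(methoxymethoxy)phenyl](3,5-dimethoxyphenyl)methanol (racemic) | COCOc1c(C(O)c2cc(OC)cc(OC)c2)c(OC)ccc1Br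
F2 | step 7 | [3-bromo-6-methoxy-2-(methoxymethoxy)phenyl](3,5-dimethoxyphenyl)methanone | COCOc1c(C(=O)c2cc(OC)cc(OC)c2)c(OC)ccc1Br
F3 | step 7 | 2-[3-bromo-6-methoxy-2-(methoxymethoxy)phenyl]-2-(3,5-dimethoxyphenyl)oxirane (racemic) | COCOc1c(C2(CO2)c3cc(OC)cc(OC)c3)c(OC)ccc1Br
F4 | step 7 | 2-[3-bromo-6-methoxy-2-(methoxymethoxy)phenyl]-2-(3,5-dimethoxyphenyl)acetaldehyde (racemic) | COCOc1c(C(C=O)c2cc(OC)cc(OC)c2)c(OC)ccc1Br
F5 | step 7 | 2-[3-bromo-6-methoxy-2-(methoxymethoxy)phenyl]-1-(2,4-dimethoxyphenyl)-2-(3,5-dimethoxyphenyl)ethanol (racemic diastereomer mixture) | COCOc1c(C(c2cc(OC)cc(OC)c2)C(O)c2ccc(OC)cc2OC)c(OC)ccc1Br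
F6 | step 7 | (2R,3R)-7-bromo-2-(2,4-dimethoxyphenyl)-3-(3,5-dimethoxyphenyl)-4-methoxy-2,3-dihydro-1-benzofuran (enantiomer of 18) | Brc1ccc(OC)c2c1O[C@@H](c1ccc(OC)cc1OC)[C@@H]2c1cc(OC)cc(OC)c1
F7 | step 15 | (3,5-dimethoxyphenyl){4-[(E)-2-(4-methoxyphenyl)ethenyl]-2,6-bis(methoxymethoxy)phenyl}methanol (racemic) | COCOc1cc(/C=C/c2ccc(OC)cc2)cc(OCOC)c1C(O)c1cc(OC)cc(OC)c1
F8 | step 15 | (3,5-dimethoxyphenyl){4-[(E)-2-(4-methoxyphenyl)ethenyl]-2,6-bis(methoxymethoxy)phenyl}methanone | COCOc1cc(/C=C/c2ccc(OC)cc2)cc(OCOC)c1C(=O)c1cc(OC)cc(OC)c1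
F9 | step 15 | 2-(3,5-dimethoxyphenyl)-2-{4-[(E)-2-(4-methoxyphenyl)ethenyl]-2,6-bis(methoxymethoxy)phenyl}oxirane (racemic) | COCOc1cc(/C=C/c2ccc(OC)cc2)cc(OCOC)c1C3(CO3)c3cc(OC)cc(OC)c3
F10 | step 15 | 2-(3,5-dimethoxyphenyl)-2-{4-[(E)-2-(4-methoxyphenyl)ethenyl]-2,6-bis(methoxymethoxy)phenyl}acetaldehyde (racemic) | COCOc1cc(/C=C/c2ccc(OC)cc2)cc(OCOC)c1C(C=O)c1cc(OC)cc(OC)c1
F11 | step 15 | 1-[(2S,3S)-2-(2,4-dimethoxyphenyl)-3-(3,5-dimethoxyphenyl)-4-methoxy-2,3-dihydro-1-benzofuran-7-yl]-2-(3,5-dimethoxyphenyl)-2-{4-[(E)-2-(4-methoxyphenyl)ethenyl]-2,6-bis(methoxymethoxy)phenyl}ethanol (mixture at both new centres) | COCOc1cc(/C=C/c2ccc(OC)cc2)cc(OCOC)c1C(c1cc(OC)cc(OC)c1)C(O)c1ccc(OC)c2c1O[C@H](c1ccc(OC)cc1OC)[C@H]2c1cc(OC)cc(OC)c1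
F12 | step 15 | (2R,3R)-2-[(2S,3S)-2-(2,4-dimethoxyphenyl)-3-(3,5-dimethoxyphenyl)-4-methoxy-2,3-dihydro-1-benzofuran-7-yl]-3-(3,5-dimethoxyphenyl)-6-[(E)-2-(4-methoxyphenyl)ethenyl]-2,3-dihydro-1-benzofuran-4-ol (C2,C3 diastereomer of 33) | COc1ccc(/C=C/c2cc(O)c3c(c2)O[C@@H](c2ccc(OC)c4c2O[C@H](c2ccc(OC)cc2OC)[C@H]4c2cc(OC)cc(OC)c2)[C@@H]3c2cc(OC)cc(OC)c2)cc1
F0 | step 18 | none | none
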